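## Retrosynthetic overview
1. Colleterpenol ⇒ 14-membered ring carrying removable sulfur at C1 and C12; both C–S bonds are cleaved reductively at the end.
2. Key bond C1–C14, which closes the ring: a sulfonyl-stabilised allyl anion at farnesyl C1, a carbon that is normally an electrophile, opens the C14–C15 epoxide with inversion. In the same flask a thio-stabilised allyl anion at C12 first displaces a tosylate at C13.
3. The C13/C14 bis-electrophile is the (2R,3S)-epoxy tosylate of (2Z,6E)-farnesol, made by Sharpless epoxidation. The Z-olefin geometry plus anti opening gives the (14R,15S) pair.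
4. (2Z,6E)-Farnesol ⇒ propyne + geranyl bromide + CH2O, then syn-carbomagnesiation with MeMgBr. The C1/C12 bis-nucleophile ⇒ (E,E)-farnesol by sulfone formation, SeO2 oxidation and PhSSPh/Bu3P.
5. Ring order: oxirane in step 3, then the 14-membered carbocycle in step 7, where the oxirane is consumed.

Assumption: atoms are numbered along the hexaprenyl chain (ring = C1–C14, ring CH = C14, carbinol carbon = C15). With this numbering the target SMILES reads (14R,15S), with all olefins E.

## Route

Step 1
Reactants: 1 propyne; 2 geranyl bromide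
Product: 5 (E)-7,11-dimethyldodeca-6,10-dien-2-yn-1-ol, via 1,3-dilithiopropyne 3 (not isolated), via lithium enynide 4 (not isolated)
Conditions: n-BuLi (2.1 equiv), TMEDA, Et2O/hexane, −78 → 25 °C; 2, THF, −78 → 0 °C; (CH2O)n, 0 → 25 °C; H2O
Reagents that add atoms: paraformaldehyde (as formaldehyde), C=O
Why: 1,3-Dilithiopropyne reacts first at its more nucleophilic sp3 terminus in an SN2 allylation of 2 (E-olefin untouched), and the remaining lithium acetylide then adds to formaldehyde (sequential dianion alkylation and acetylide hydroxymethylation); no stereocentre is formed.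

Step 2
Reactants: 5 (E)-7,11-dimethyldodeca-6,10-dien-2-yn-1-ol
Product: 7 (2Z,6E)-farnesol, via alkenylmagnesium alkoxide 6 (not isolated)
Conditions: MeMgBr (5 equiv), Fe(acac)3 (15 mol %), THF, 0 → 25 °C; H2O
Reagents that add atoms: methylmagnesium bromide, C[Mg]Br
Why: Alkoxide-directed iron-catalysed syn-carbomagnesiation puts CH3 on the distal alkyne carbon and Mg on C2, so protonolysis leaves the homogeranyl chain cis to CH2OH, giving the 2Z olefin that later encodes the C14/C15 relative configuration.

Step 3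
Reactants: 7 (2Z,6E)-farnesol
Product: 9 [(2R,3S)-3-[(3E)-4,8-dimethylnona-3,7-dien-1-yl]-3-methyloxiran-2-yl]methyl 4-methylbenzenesulfonate, via epoxy alcohol 8 (not isolated)
Conditions: Ti(Oi-Pr)4 (10 mol %), D-(−)-DIPT (13 mol %), t-BuOOH, 4 Å MS, CH2Cl2, −20 °C; P(OMe)3; then TsCl, Et3N, DMAP (cat.), −10 °C
Reagents that add atoms: tert-butyl hydroperoxide, CC(C)(C)OO; 4-toluenesulfonyl chloride, Cc1ccc(cc1)S(=O)(=O)Cl
Why: Sharpless asymmetric epoxidation touches only the allylic-alcohol olefin and with D-(−)-tartrate gives the (2R,3S) cis-epoxide (≥90 % ee expected; C15 = S is already final, C14 still has to be inverted), and in situ sulfonylation makes C13 a primary electrophile without handling the epoxy alcohol.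

Step 4
Reactants: 10 (2E,6E)-farnesol
Product: 12 (2E,6E)-farnesyl phenyl sulfone, via farnesyl bromide 11 (not isolated)
Conditions: PBr3 (0.4 equiv), THF, 0 °C; then PhSO2Na, DMF, 25 °C
Reagents that add atoms: sodium benzenesulfinate, [Na+].[O-]S(=O)c1ccccc1
Why: SN2 bromination of the primary allylic alcohol followed by S-alkylation of the sulfinate gives the allylic sulfone with both E-olefins retained; no stereocentre is formed.

Step 5
Reactants: 12 (2E,6E)-farnesyl phenyl sulfone
Product: 13 (2E,6E,10E)-2,6,10-trimethyl-12-(phenylsulfonyl)dodeca-2,6,10-trien-1-ol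
Conditions: SeO2 (10 mol %), t-BuOOH, salicylic acid (10 mol %), CH2Cl2, 0 → 25 °C
Reagents that add atoms: selenium dioxide, O=[Se]=O; tert-butyl hydroperoxide, CC(C)(C)OO
Why: Catalytic SeO2 allylic hydroxylation (ene reaction then [2,3]-shift) selects the E-methyl of the terminal, most electron-rich olefin, because the C2=C3 olefin is deactivated by the sulfone.

Step 6
Reactants: 13 (2E,6E,10E)-2,6,10-trimethyl-12-(phenylsulfonyl)dodeca-2,6,10-trien-1-ol
Product: 14 [(2E,6E,10E)-3,7,11-trimethyl-12-(phenylsulfanyl)dodeca-2,6,10-trien-1-yl] phenyl sulfone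
Conditions: PhSSPh, n-Bu3P, THF, 0 → 25 °C
Reagents that add atoms: diphenyl disulfide, c1ccccc1SSc1ccccc1
Why: In this Hata-type oxidation–reduction condensation thiolate displaces the alkoxyphosphonium salt of the primary allylic alcohol by SN2, without allylic shift or loss of E geometry, under neutral conditions that leave the acidic sulfone CH2 alone.

Step 7
Reactants: 14 [(2E,6E,10E)-3,7,11-trimethyl-12-(phenylsulfanyl)dodeca-2,6,10-trien-1-yl] phenyl sulfone; 9 the (2R,3S)-epoxy tosylate
Product: 17 (2S,5E)-6,10-dimethyl-2-[(1S,3E,7E,11E)-4,8,12-trimethyl-2-(phenylsulfonyl)-13-(phenylsulfanyl)cyclotetradeca-3,7,11-trien-1-yl]undeca-5,9-dien-2-ol (epimers at the two sulfur-bearing carbons; ring C1 has the spatial arrangement of the target and reads S only because the sulfonyl carbon outranks the carbinol carbon), via C1/C12-dilithio dianion 15 (not isolated), via C1-lithio epoxy sulfone 16 (not isolated)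
Conditions: n-BuLi (2.05 equiv), TMEDA, THF, −78 → −25 °C; 9 (0.95 equiv), −78 → −40 °C; cannulate into THF–HMPA (10:1, final 2 mM), 25 → 45 °C; H2O
Reagents that add atoms: none
Why: Proposed new method: two sulfur-stabilised allyl carbanions (reversed-polarity forms of the normally electrophilic prenyl termini C12 and C1) are generated together and used in order of basicity – the thioallyl-lithium (pKa ≈ 30) displaces the primary tosylate first by α-alkylation, leaving a C12–H that the remaining anion cannot deprotonate (so no 3-exo cyclopropane forms), and on dilution and warming the surviving sulfonylallyl-lithium (pKa ≈ 23) opens the epoxide 14-exo at its CH carbon by SN2 with inversion, joining two innately electrophilic carbons and converting the cis-epoxide into the (14R,15S) pair with C15–O untouched; the closest known chemistry is Hauser-type dianion alkylation and the intramolecular epoxide opening by sulfur-stabilised allyl anions used to close 10- to 14-membered terpenoid rings.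

Step 8
Reactants: 17 macrocyclic hydroxy sulfone sulfide
Product: 18 (2S,5E)-6,10-dimethyl-2-[(1S,3E,7E,11E)-4,8,12-trimethyl-2,13-bis(phenylsulfonyl)cyclotetradeca-3,7,11-trien-1-yl]undeca-5,9-dien-2-ol (epimers at ring C2 and C13)
Conditions: (NH4)6Mo7O24·4H2O (10 mol %), 30 % H2O2, EtOH, 0 → 25 °C
Reagents that add atoms: hydrogen peroxide, OO
Why: Peroxomolybdate/H2O2 oxidises sulfide to sulfone much faster than it epoxidises unactivated trisubstituted olefins, giving two allylic sulfones that can be removed by one mechanism, while C14 and C15 are untouched.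

Step 9
Reactants: 18 macrocyclic bis-sulfone
Product: 19 colleterpenol, (2S,5E)-6,10-dimethyl-2-[(1R,3E,7E,11E)-4,8,12-trimethylcyclotetradeca-3,7,11-trien-1-yl]undeca-5,9-dien-2-ol
Conditions: PdCl2(dppp) (10 mol %), LiHBEt3 (6 equiv), THF, 0 → 25 °C; H2O
Reagents that add atoms: none
Why: Palladium-catalysed allylic hydrogenolysis (ionisation to π-allyl-Pd, then hydride transfer from LiHBEt3) replaces each sulfonyl group by H at the carbon that carried it, keeping olefin position and E geometry, erasing the two undefined stereocentres and leaving C14 (R) and C15 (S) intact.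

## Compound list
1 | propyne | CC#C | starting material
2 | geranyl bromide | CC(C)=CCC/C(C)=C/CBr | starting material
3 | 1,3-dilithiopropyne | [Li]CC#C[Li] | intermediate
4 | lithium (E)-6,10-dimethylundeca-5,9-dien-1-yn-1-ide | CC(C)=CCC/C(C)=C/CCC#C[Li] | intermediate
5 | (E)-7,11-dimethyldodeca-6,10-dien-2-yn-1-ol | CC(C)=CCC/C(C)=C/CCC#CCO | intermediate
6 | C2-bromomagnesio (2Z,6E)-farnesol bromomagnesium alkoxide | CC(C)=CCC/C(C)=C/CC/C(C)=C(/[Mg]Br)CO[Mg]Br | intermediate
7 | (2Z,6E)-farnesol | CC(C)=CCC/C(C)=C/CC/C(C)=C\CO | intermediate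
8 | (2R,3S)-2,3-epoxy-(6E)-farnesol (cis-epoxide) | CC(C)=CCC/C(C)=C/CC[C@]1(C)O[C@@H]1CO | intermediate
9 | (2R,3S)-2,3-epoxy-(6E)-farnesyl tosylate | CC(C)=CCC/C(C)=C/CC[C@]1(C)O[C@@H]1COS(=O)(=O)c2ccc(C)cc2 | intermediate
10 | (2E,6E)-farnesol | CC(C)=CCC/C(C)=C/CC/C(C)=C/CO | starting material
11 | (2E,6E)-farnesyl bromide | CC(C)=CCC/C(C)=C/CC/C(C)=C/CBr | intermediate
12 | (2E,6E)-farnesyl phenyl sulfone | CC(C)=CCC/C(C)=C/CC/C(C)=C/CS(=O)(=O)c1ccccc1 | intermediate
13 | (2E,6E,10E)-12-hydroxyfarnesyl phenyl sulfone | OC/C(C)=C/CC/C(C)=C/CC/C(C)=C/CS(=O)(=O)c1ccccc1 | intermediate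
14 | (2E,6E,10E)-12-(phenylsulfanyl)farnesyl phenyl sulfone | c1ccccc1SC/C(C)=C/CC/C(C)=C/CC/C(C)=C/CS(=O)(=O)c1ccccc1 | intermediate
15 | C1,C12-dilithio derivative of 14 | c1ccccc1SC([Li])/C(C)=C/CC/C(C)=C/CC/C(C)=C/C([Li])S(=O)(=O)c1ccccc1 | intermediate
16 | open-chain C1-lithio (14R,15S)-epoxy sulfone sulfide | CC(C)=CCC/C(C)=C/CC[C@]1(C)O[C@@H]1CC(Sc2ccccc2)/C(C)=C/CC/C(C)=C/CC/C(C)=C/C([Li])S(=O)(=O)c2ccccc2 | intermediate
17 | macrocyclic C1-sulfone C12-sulfide tertiary alcohol | CC(C)=CCC/C(C)=C/CC[C@](C)(O)[C@H]1C(S(=O)(=O)c2ccccc2)/C=C(\C)CC/C=C(\C)CC/C=C(\C)C(Sc2ccccc2)C1 | intermediate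
18 | macrocyclic C1,C12-bis-sulfone tertiary alcohol | CC(C)=CCC/C(C)=C/CC[C@](C)(O)[C@H]1C(S(=O)(=O)c2ccccc2)/C=C(\C)CC/C=C(\C)CC/C=C(\C)C(S(=O)(=O)c2ccccc2)C1 | intermediate
19 | colleterpenol | CC(C)=CCC/C(C)=C/CC[C@](C)(O)[C@H]1C/C=C(\C)CC/C=C(\C)CC/C=C(\C)CC1 | target

## Step count and risks
Total step count: 9. Longest linear sequence: 6 (steps 1-2-3-7-8-9, or 4-5-6-7-8-9).

**Step 7 (highest risk).** Four things could go wrong:
- Dianion formation may compete with ortho-lithiation of the sulfone.
- The thioallyl anion may alkylate partly at its γ-carbon.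
- The sulfonyl carbanion may be too weak a nucleophile for a trisubstituted epoxide at macrocyclisation dilution.
- The E geometry of C10=C11 may erode in the thioallyl-lithium during the −25 °C ageing.

The fallback separates the two anions in time and closes the ring with the more nucleophilic thio-stabilised anion. It sets out from 10 (and uses 9) and returns at 18. Acetylation of 10 (Ac2O, pyridine) gives (2E,6E)-farnesyl acetate F1. SeO2/t-BuOOH gives 12-hydroxyfarnesyl acetate F2, and PhSSPh/n-Bu3P gives 12-(phenylsulfanyl)farnesyl acetate F3. K2CO3/MeOH then gives 12-(phenylsulfanyl)farnesol F4. Its O,C-dianion (n-BuLi, 2 equiv, TMEDA) has only one carbanion and is alkylated at C12 by 9 to give the open-chain epoxy alcohol F5. A second PhSSPh/n-Bu3P reaction gives the epoxy bis-sulfide F6. With n-BuLi/DABCO at high dilution only the C1 methylene is lithiated, because C12–H is tertiary, and the thioallyl anion opens the epoxide with inversion to the macrocyclic bis-sulfide alcohol F7. Molybdate/H2O2 oxidation of both sulfides gives 18.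

**Step 9.** The π-allyl unit at C10–C12 has two secondary termini. Hydride could therefore enter at C10 and move the olefin to C11=C12. A Grob-type cleavage of the C15 alkoxide against the C1 π-allyl is a minor risk.

The fallback removes the two sulfur groups by different, regiospecific mechanisms. It sets out from 17 and returns at 19. Pd/LiHBEt3 on 17 cleaves only the C1 sulfone, which has an unambiguous prenyl-type π-allyl, and gives the C12-sulfide macrocycle F8. One equivalent of mCPBA at −78 °C gives the allylic sulfoxide F9. Et2NH in MeOH drives its Mislow–Evans [2,3]-shift to the transposed C10 allylic alcohol F10, which has a C11=C12 olefin. Mitsunobu reaction of F10 with 2-nitrobenzenesulfonylhydrazide (PPh3, DEAD), followed by in situ loss of sulfinic acid and N2, is a reductive 1,3-transposition. It delivers H to C12 and returns the olefin to C10=C11, giving 19.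

**Step 2.** The iron-catalysed carbomagnesiation may stall or give reduced by-products on this polyene alkynol. The Z-purity obtained here fixes the final diastereomeric purity.

The fallback changes the method of olefin construction to cuprate addition to an ynoate. It sets out from acetylide 4 in the flask of step 1 and returns at 7. Trapping 4 with methyl chloroformate gives methyl (E)-7,11-dimethyldodeca-6,10-dien-2-ynoate F11. Me2CuLi at −78 °C adds syn to give methyl (2Z,6E)-farnesoate F12. DIBAL-H reduction gives 7.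

## Further compounds
F1 | step 7 | (2E,6E)-farnesyl acetate | CC(C)=CCC/C(C)=C/CC/C(C)=C/COC(C)=O
F2 | step 7 | (2E,6E,10E)-12-hydroxyfarnesyl acetate | OC/C(C)=C/CC/C(C)=C/CC/C(C)=C/COC(C)=O
F3 | step 7 | (2E,6E,10E)-12-(phenylsulfanyl)farnesyl acetate | c1ccccc1SC/C(C)=C/CC/C(C)=C/CC/C(C)=C/COC(C)=O
F4 | step 7 | (2E,6E,10E)-12-(phenylsulfanyl)farnesol | c1ccccc1SC/C(C)=C/CC/C(C)=C/CC/C(C)=C/CO
F5 | step 7 | open-chain (14R,15S)-epoxy C12-sulfide C1-alcohol | CC(C)=CCC/C(C)=C/CC[C@]1(C)O[C@@H]1CC(Sc2ccccc2)/C(C)=C/CC/C(C)=C/CC/C(C)=C/CO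
F6 | step 7 | open-chain (14R,15S)-epoxy C1,C12-bis-sulfide | CC(C)=CCC/C(C)=C/CC[C@]1(C)O[C@@H]1CC(Sc2ccccc2)/C(C)=C/CC/C(C)=C/CC/C(C)=C/CSc2ccccc2
F7 | step 7 | macrocyclic C1,C12-bis-sulfide tertiary alcohol (C14/C15 as in 19) | CC(C)=CCC/C(C)=C/CC[C@](C)(O)[C@H]1C(Sc2ccccc2)/C=C(\C)CC/C=C(\C)CC/C=C(\C)C(Sc2ccccc2)C1
F8 | step 9 | C12-(phenylsulfanyl)colleterpenol | CC(C)=CCC/C(C)=C/CC[C@](C)(O)[C@H]1C/C=C(\C)CC/C=C(\C)CC/C=C(\C)C(Sc2ccccc2)C1
F9 | step 9 | C12-(phenylsulfinyl)colleterpenol | CC(C)=CCC/C(C)=C/CC[C@](C)(O)[C@H]1C/C=C(\C)CC/C=C(\C)CC/C=C(\C)C(S(=O)c2ccccc2)C1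
F10 | step 9 | C10-hydroxy C11=C12 (E) transposed isomer of colleterpenol | CC(C)=CCC/C(C)=C/CC[C@](C)(O)[C@H]1C/C=C(\C)CC/C=C(\C)CCC(O)/C(C)=C/C1
F11 | step 2 | methyl (E)-7,11-dimethyldodeca-6,10-dien-2-ynoate | CC(C)=CCC/C(C)=C/CCC#CC(=O)OC
F12 | step 2 | methyl (2Z,6E)-farnesoate | CC(C)=CCC/C(C)=C/CC/C(C)=C\C(=O)OC
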